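The diaryl ether between the phenolic oxygen of para-bridged ring D and C3 of ring C is formed second to last, closing the 18-membered ring. The step exploits the free hydroxyl on C4 of ring C, ortho to that ether carbon: it is carried as a formyl group, which activates a C3 fluoride for intramolecular SNAr by the ring D phenoxide, released in the same flask from its silyl ether. The hydroxyl on ring A is likewise carried as the native aldehyde of 2-bromoisovanillin, so one double Dakin oxidation finishes the synthesis. The precursor is an acyclic bis(bibenzyl) dialdehyde assembled by a Chan–Lam coupling and two Heck reactions.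

Key step: step 5

Remark: ring A is the methoxy/hydroxy ring, ring B the meta-linked aryloxy ring, ring C the hydroxylated ring that carries the ether on C3 (chain on C1, hydroxyl on C4), and ring D the para-linked ring. Compounds 1, 2, 4 and 6 are taken as commercially available.

Step 1
Reactants: 1 2-bromo-3-hydroxy-4-methoxybenzaldehyde (2-bromoisovanillin); 2 (3-ethenylphenyl)boronic acid
Product: 3 2-bromo-3-(3-ethenylphenoxy)-4-methoxybenzaldehyde
Conditions: Cu(OAc)2 (1.5 equiv), pyridine, 4 Å MS, CH2Cl2, air, rt
Reagents that add atoms: none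
Why: Chan–Lam–Evans O-arylation, which is known to tolerate phenols with two ortho substituents and should leave the aryl bromide, the aldehyde and the vinyl group untouched at room temperature.

Step 2
Reactants: 3 2-bromo-3-(3-ethenylphenoxy)-4-methoxybenzaldehyde; 4 4-bromo-2-fluorobenzaldehyde
Product: 5 2-bromo-3-{3-[(E)-2-(3-fluoro-4-formylphenyl)ethenyl]phenoxy}-4-methoxybenzaldehyde
Conditions: Pd(OAc)2, P(o-tol)3, Et3N, DMF, 90 °C
Reagents that add atoms: none
Why: Mizoroki–Heck reaction in which the unhindered, para-formyl-activated bromide of 4 should undergo oxidative addition far faster than the di-ortho-substituted bromide of 3, with syn insertion and syn β-hydride elimination giving the E-alkene.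

Step 3
Reactants: 5 2-bromo-3-{3-[(E)-2-(3-fluoro-4-formylphenyl)ethenyl]phenoxy}-4-methoxybenzaldehyde; 6 tert-butyl(4-ethenylphenoxy)dimethylsilane
Product: 7 2-{(E)-2-[4-(tert-butyldimethylsilyloxy)phenyl]ethenyl}-3-{3-[(E)-2-(3-fluoro-4-formylphenyl)ethenyl]phenoxy}-4-methoxybenzaldehyde
Conditions: Pd2(dba)3, [HP(t-Bu)3]BF4, Cy2NMe, dioxane, 90 °C
Reagents that add atoms: none
Why: Mizoroki–Heck reaction in which the bulky, electron-rich P(t-Bu)3 ligand should let zerovalent palladium insert into the hindered but formyl-activated C–Br bond, the terminal styrene 6 reacting in preference to the internal stilbene to give the E-alkene.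

Step 4
Reactants: 7 the bis-stilbene dialdehyde of step 3
Product: 8 2-{2-[4-(tert-butyldimethylsilyloxy)phenyl]ethyl}-3-{3-[2-(3-fluoro-4-formylphenyl)ethyl]phenoxy}-4-methoxybenzaldehyde
Conditions: H2 (1–4 atm), 10% Pd/C, Ph2S (cat.), EtOAc, rt
Reagents that add atoms: none
Why: Heterogeneous catalytic hydrogenation in which the Ph2S-moderated Pd/C should saturate both stilbene double bonds while leaving the aryl aldehydes, the aryl fluoride and the silyl ether intact.

Step 5
Reactants: 8 2-{2-[4-(tert-butyldimethylsilyloxy)phenyl]ethyl}-3-{3-[2-(3-fluoro-4-formylphenyl)ethyl]phenoxy}-4-methoxybenzaldehyde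
Product: 10 macrocyclic dialdehyde (the target ring system with a formyl group in place of each phenolic hydroxyl), via cesium phenoxide 9 (not isolated)
Conditions: CsF (5 equiv), DMSO, 100 °C, syringe-pump addition of 8, final concentration 0.003 M
Reagents that add atoms: none
Why: Fluoride cleaves the aryl silyl ether of 8 to the naked cesium phenoxide 9, whose oxygen adds to C3 of ring C, ortho to the formyl group, to give a Meisenheimer adduct that expels fluoride (addition–elimination SNAr). The closest known reaction type is the intramolecular SNAr macroetherification used for macrocyclic diaryl ethers, here with ortho-formyl in place of ortho-nitro activation, as in the well-established intermolecular coupling of 2-fluorobenzaldehydes with phenoxides. The 18-membered ring is closed in an exo mode at the sp2 carbon, the negative charge being taken up outside the new ring by C4 and its formyl group. No stereocenter is formed. The step needs cyclization to beat oligomerization, which slow addition into hot dilute DMSO should secure, and it needs a single electrophilic site, which the substrate secures because only ring C carries a leaving group on an activated carbon and because the ring A oxygen is still a formyl group and cannot compete as a phenoxide. The formyl activator is not removed but is turned into the C4 hydroxyl in step 6.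

Step 6
Reactants: 10 macrocyclic dialdehyde
Product: 12 CNP0179896.0 (the target macrocyclic bis(bibenzyl) diphenol), via bis-formate 11 (not isolated)
Conditions: mCPBA (2.5 equiv), CH2Cl2, 0 °C to rt; aqueous Na2S2O3/NaHCO3 wash; then K2CO3 (cat.), MeOH, 0 °C, argon
Reagents that add atoms: mCPBA (3-chloroperoxybenzoic acid), O=C(OO)c1cccc(Cl)c1
Why: Double Dakin-type sequence (Baeyer–Villiger oxidation, then formate methanolysis): both formyl groups sit on electron-rich rings (para-methoxy on ring A, ortho-aryloxy and para-alkyl on ring C), so aryl migration should give bis-formate 11, which mild methanolysis should convert into the two phenols.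

Compound list
1 | 2-bromo-3-hydroxy-4-methoxybenzaldehyde | COc1ccc(C=O)c(Br)c1O | starting material
2 | (3-ethenylphenyl)boronic acid | C=Cc1cccc(B(O)O)c1 | starting material
3 | 2-bromo-3-(3-ethenylphenoxy)-4-methoxybenzaldehyde | COc1ccc(C=O)c(Br)c1Oc1cccc(C=C)c1 | intermediate
4 | 4-bromo-2-fluorobenzaldehyde | O=Cc1ccc(Br)cc1F | starting material
5 | 2-bromo-3-{3-[(E)-2-(3-fluoro-4-formylphenyl)ethenyl]phenoxy}-4-methoxybenzaldehyde | COc1ccc(C=O)c(Br)c1Oc1cccc(/C=C/c2ccc(C=O)c(F)c2)c1 | intermediate
6 | tert-butyl(4-ethenylphenoxy)dimethylsilane | C=Cc1ccc(O[Si](C)(C)C(C)(C)C)cc1 | starting material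
7 | 2-{(E)-2-[4-(tert-butyldimethylsilyloxy)phenyl]ethenyl}-3-{3-[(E)-2-(3-fluoro-4-formylphenyl)ethenyl]phenoxy}-4-methoxybenzaldehyde | COc1ccc(C=O)c(/C=C/c2ccc(O[Si](C)(C)C(C)(C)C)cc2)c1Oc1cccc(/C=C/c2ccc(C=O)c(F)c2)c1 | intermediate
8 | 2-{2-[4-(tert-butyldimethylsilyloxy)phenyl]ethyl}-3-{3-[2-(3-fluoro-4-formylphenyl)ethyl]phenoxy}-4-methoxybenzaldehyde | COc1ccc(C=O)c(CCc2ccc(O[Si](C)(C)C(C)(C)C)cc2)c1Oc1cccc(CCc2ccc(C=O)c(F)c2)c1 | intermediate
9 | cesium 4-{2-[2-formyl-6-{3-[2-(3-fluoro-4-formylphenyl)ethyl]phenoxy}-5-methoxyphenyl]ethyl}phenoxide | COc1ccc(C=O)c(CCc2ccc([O-])cc2)c1Oc1cccc(CCc2ccc(C=O)c(F)c2)c1.[Cs+] | intermediate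
10 | macrocyclic dialdehyde (formyl on C4 of ring A and on C4 of ring C of the target ring system) | COc1ccc(C=O)c2c1Oc1cccc(c1)CCc1ccc(C=O)c(c1)Oc1ccc(cc1)CC2 | intermediate
11 | macrocyclic bis(formate ester) of the target (both phenols as O-formyl) | COc1ccc(OC=O)c2c1Oc1cccc(c1)CCc1ccc(OC=O)c(c1)Oc1ccc(cc1)CC2 | intermediate
12 | CNP0179896.0, 18-membered bis(bibenzyl) macrocycle with methoxy and hydroxyl on ring A and hydroxyl on ring C | COc1ccc(O)c2c1Oc1cccc(c1)CCc1ccc(O)c(c1)Oc1ccc(cc1)CC2 | target

Total step count: 6. Longest linear sequence: 6 steps (1 to 12).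

Steps most likely to fail

Step 5. The formyl group is a weaker SNAr activator than a nitro group, so ring closure may be slow enough for intermolecular etherification (oligomer formation) or base-induced degradation of the aldehydes to take over. The fallback swaps the activator for a cyano group and adjusts the oxidation level afterwards; it sets out from 3 and comes back to the route at 10. Heck coupling of 3 with 4-bromo-2-fluorobenzonitrile under the conditions of step 2 should give the stilbene nitrile F1. A second Heck coupling with 6 as in step 3 should give the bis-stilbene nitrile F2, and hydrogenation as in step 4 should give the saturated nitrile F3. CsF in DMF at 60 °C under high dilution should then close the ring at the much more electrophilic ortho-cyano fluoride to give the macrocyclic nitrile aldehyde F4. Excess i-Bu2AlH (CH2Cl2, −78 °C, aqueous Rochelle salt work-up) should reduce the nitrile to the aldehyde and the ring A aldehyde to the benzylic alcohol, giving the hydroxymethyl aldehyde F5. MnO2 in CH2Cl2 should reoxidize the benzylic alcohol and deliver 10.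

Step 3. Oxidative addition and alkene insertion at the bromide flanked by a formyl and an aryloxy group may be sluggish, so that reduction of the C–Br bond or catalyst decomposition competes. The fallback changes the order of bond formation so that the Heck reaction runs on the smaller bromophenol; it sets out from 1 and comes back at 7. Heck coupling of 1 with 6 (Pd2(dba)3, [HP(t-Bu)3]BF4, Cy2NMe, dioxane, 80 °C) should give the hydroxy stilbene aldehyde F6. Chan–Lam–Evans arylation of its phenol with 2 (Cu(OAc)2, pyridine, 4 Å MS, CH2Cl2, air) should give the vinyl diaryl ether F7. Heck coupling of F7 with 4 under the conditions of step 2, now with no competing internal bromide, should give 7.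

Step 1. Transmetalation and C–O bond formation at the phenol flanked by bromine and methoxy may be slow, so that protodeboronation and oxidative homocoupling consume the boronic acid. The fallback replaces the oxidative boronic acid coupling by an Ullmann-type etherification with an aryl iodide; it sets out from 1 and comes back at 3. Compound 1 and 1-ethenyl-3-iodobenzene with CuI, picolinic acid and K3PO4 in DMSO at 80 °C should give 3 directly, the aryl iodide reacting in preference to the hindered bromide of 1.

Further compounds
F1 | step 5 | 4-[(E)-2-{3-[2-bromo-3-formyl-6-methoxyphenoxy]phenyl}ethenyl]-2-fluorobenzonitrile | COc1ccc(C=O)c(Br)c1Oc1cccc(/C=C/c2ccc(C#N)c(F)c2)c1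
F2 | step 5 | 4-[(E)-2-{3-[2-{(E)-2-[4-(tert-butyldimethylsilyloxy)phenyl]ethenyl}-3-formyl-6-methoxyphenoxy]phenyl}ethenyl]-2-fluorobenzonitrile | COc1ccc(C=O)c(/C=C/c2ccc(O[Si](C)(C)C(C)(C)C)cc2)c1Oc1cccc(/C=C/c2ccc(C#N)c(F)c2)c1
F3 | step 5 | 4-[2-{3-[2-{2-[4-(tert-butyldimethylsilyloxy)phenyl]ethyl}-3-formyl-6-methoxyphenoxy]phenyl}ethyl]-2-fluorobenzonitrile | COc1ccc(C=O)c(CCc2ccc(O[Si](C)(C)C(C)(C)C)cc2)c1Oc1cccc(CCc2ccc(C#N)c(F)c2)c1
F4 | step 5 | macrocyclic nitrile aldehyde (formyl on C4 of ring A, cyano on C4 of ring C) | COc1ccc(C=O)c2c1Oc1cccc(c1)CCc1ccc(C#N)c(c1)Oc1ccc(cc1)CC2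
F5 | step 5 | macrocyclic hydroxymethyl aldehyde (hydroxymethyl on C4 of ring A, formyl on C4 of ring C) | COc1ccc(CO)c2c1Oc1cccc(c1)CCc1ccc(C=O)c(c1)Oc1ccc(cc1)CC2
F6 | step 3 | 2-{(E)-2-[4-(tert-butyldimethylsilyloxy)phenyl]ethenyl}-3-hydroxy-4-methoxybenzaldehyde | COc1ccc(C=O)c(/C=C/c2ccc(O[Si](C)(C)C(C)(C)C)cc2)c1O
F7 | step 3 | 2-{(E)-2-[4-(tert-butyldimethylsilyloxy)phenyl]ethenyl}-3-(3-ethenylphenoxy)-4-methoxybenzaldehyde | COc1ccc(C=O)c(/C=C/c2ccc(O[Si](C)(C)C(C)(C)C)cc2)c1Oc1cccc(C=C)c1
F0 | step 1 | none | none
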